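The cyclohexene ring (C1–C6, carotenoid numbering) is cut at C1–C2 and C5–C6. The quaternary C1 with its two methyls and the neighbouring C6 methine carrying C7 map onto the β-carbon, α-carbon and formyl group of 3-methylbut-2-enal. C2–C5, with oxygen at C3 and methyl at C5, map onto a 2-silyloxypenta-1,3-diene made from (E)-pent-3-en-2-one. A single catalytic enantioselective Diels–Alder reaction joins the two, closes the ring, fixes C6 and leaves a C3=C4 silyl enol ether from which C4=C5 and the C3 hydroxyl are later drawn. The polyene is then grown from C7 by phosphorus olefinations.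

Key step: step 2

Remark on locants: carotenoid numbering is used throughout; in cycloadduct 4 the formyl carbon is C7 and the ring carbon that bears it is C6.
Assumption: enal 3 is taken to bind the boron Lewis acid in the s-trans, formyl C–H···O mode, for which the (R)-configured catalyst exposes the Si face of the α-carbon; if the other binding mode operates, the (S)-catalyst is used instead.

Step 1
Reactants: 1 (E)-pent-3-en-2-one
Product: 2 (E)-2-(tert-butyldimethylsilyloxy)penta-1,3-diene
Conditions: TBSOTf, Et3N, CH2Cl2, 0 °C → rt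
Reagents that add atoms: tert-butyldimethylsilyl trifluoromethanesulfonate (TBSOTf), CC(C)(C)[Si](C)(C)OS(=O)(=O)C(F)(F)F
Why: Silyl enol ether formation by soft enolisation, in which the amine removes a proton from the acetyl methyl group of the silyl-activated enone, should give the cross-conjugated 2-silyloxy-1,3-diene with the E olefin untouched.

Step 2
Reactants: 2 (E)-2-(tert-butyldimethylsilyloxy)penta-1,3-diene, 3 3-methylbut-2-enal
Product: 4 (1S,2S)-4-(tert-butyldimethylsilyloxy)-2,6,6-trimethylcyclohex-3-ene-1-carbaldehyde (formyl and 2-methyl cis)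
Conditions: (R)-3,3-diphenyl-1-(2-methylphenyl)tetrahydro-1H,3H-pyrrolo[1,2-c][1,3,2]oxazaborole (20 mol%), Tf2NH (20 mol%), CH2Cl2, −78 → −20 °C
Reagents that add atoms: none
Why: Proposed new method: the N-protonated oxazaborolidine binds the formyl oxygen of s-trans 3 and lowers its LUMO so that 2 adds in a concerted, asynchronous [4+2] fashion, the CH2 terminus bonding to the β-carbon (future C1) ahead of the methyl-bearing terminus bonding to the α-carbon (future C6); the closest known reactions are oxazaborolidinium-catalysed Diels–Alder additions of 2-silyloxydienes to less substituted enals and achiral Lewis-acid Diels–Alder additions of hindered silyloxydienes to β,β-dimethyl enones. The six-membered carbocycle closes by intermolecular suprafacial–suprafacial [4+2] cycloaddition, both ring bonds (C1–C2 and C5–C6) being made in this one step. C6 is controlled by the catalyst, whose aryl groups screen one face of the bound enal so that the diene meets the Si face of the α-carbon; C5 follows from the E geometry of the diene and endo placement of the formyl group and is erased in step 4, so endo/exo leakage is harmless. The step needs regioselectivity, secured in the substrate because the 2-silyloxy group (para-directing) and the terminal methyl (ortho-directing) both place the largest HOMO coefficient on the CH2 terminus, matched to the β-carbon of the enal. It also needs cycloaddition to outrun Mukaiyama aldol addition at the formyl carbon, which the bulky silyl group, the low temperature and the non-nucleophilic triflimide counter-ion favour.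

Step 3
Reactants: 4 (1S,2S)-4-(tert-butyldimethylsilyloxy)-2,6,6-trimethylcyclohex-3-ene-1-carbaldehyde, 5 triethyl 3-methyl-4-phosphonocrotonate
Product: 7 ethyl (2E,4E)-5-[(1S,2R)-4-(tert-butyldimethylsilyloxy)-2,6,6-trimethylcyclohex-3-en-1-yl]-3-methylpenta-2,4-dienoate, via lithiated phosphonate 6 (not isolated)
Conditions: 5, LiN(SiMe3)2, THF/DMPU, −78 °C; then 4, −78 → 0 °C
Reagents that add atoms: none
Why: Horner–Wadsworth–Emmons olefination with the pre-formed lithium phosphonate should give the (4E) olefin and mainly the (2E) ester (minor 2Z isomer removed by chromatography); it is run here because C6 is only α to a formyl group and has no leaving group at C3, and adding the aldehyde to base-free carbanion at −78 °C is meant to outrun enolisation.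

Step 4
Reactants: 7 ethyl (2E,4E)-5-[(1S,2R)-4-(tert-butyldimethylsilyloxy)-2,6,6-trimethylcyclohex-3-en-1-yl]-3-methylpenta-2,4-dienoate
Product: 8 ethyl (2E,4E)-3-methyl-5-[(1R)-2,6,6-trimethyl-4-oxocyclohex-2-en-1-yl]penta-2,4-dienoate
Conditions: Pd(OAc)2 (1.1 equiv), MeCN, rt → 40 °C
Reagents that add atoms: none
Why: Saegusa–Ito oxidation, in which the silyl enol ether gives a C4-bound enolate of divalent palladium and syn β-hydride elimination of the C5 hydrogen releases zerovalent palladium, should place the enone at C3/C4=C5 regiospecifically, erase C5 and leave C6 untouched (the quaternary C1 blocks any second dehydrogenation).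

Step 5
Reactants: 8 ethyl (2E,4E)-3-methyl-5-[(1R)-2,6,6-trimethyl-4-oxocyclohex-2-en-1-yl]penta-2,4-dienoate
Product: 9 ethyl (2E,4E)-5-[(1R,4S)-4-hydroxy-2,6,6-trimethylcyclohex-2-en-1-yl]-3-methylpenta-2,4-dienoate (hydroxyl cis to the side chain)
Conditions: NaBH4, CeCl3·7H2O, MeOH, −40 °C
Reagents that add atoms: none
Why: Luche 1,2-reduction, in which the small methoxyborohydride adds axially to C3 on the face away from the pseudo-axial C6 side chain, should give the pseudo-equatorial hydroxyl cis to that chain (3S by substrate control, minor trans epimer removed by chromatography) and leave the dienoate and the C6 hydrogen alone in the nearly neutral medium.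

Step 6
Reactants: 9 ethyl (2E,4E)-5-[(1R,4S)-4-hydroxy-2,6,6-trimethylcyclohex-2-en-1-yl]-3-methylpenta-2,4-dienoate
Product: 10 ethyl (2E,4E)-5-[(1R,4S)-4-(tert-butyldimethylsilyloxy)-2,6,6-trimethylcyclohex-2-en-1-yl]-3-methylpenta-2,4-dienoate
Conditions: TBSCl, imidazole, DMF, rt
Reagents that add atoms: tert-butyldimethylsilyl chloride (TBSCl), CC(C)(C)[Si](C)(C)Cl
Why: Imidazole-promoted silylation of the secondary allylic alcohol is routine and masks the acid- and ionisation-prone C3 oxygen for the phosphonium and ylide chemistry that follows.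

Step 7
Reactants: 10 ethyl (2E,4E)-5-[(1R,4S)-4-(tert-butyldimethylsilyloxy)-2,6,6-trimethylcyclohex-2-en-1-yl]-3-methylpenta-2,4-dienoate
Product: 11 (2E,4E)-5-[(1R,4S)-4-(tert-butyldimethylsilyloxy)-2,6,6-trimethylcyclohex-2-en-1-yl]-3-methylpenta-2,4-dien-1-ol
Conditions: i-Bu2AlH (2.3 equiv), CH2Cl2, −78 °C; aq. sodium potassium tartrate
Reagents that add atoms: none
Why: Hydride reduction of a conjugated ester with i-Bu2AlH stops cleanly at the allylic alcohol by 1,2-addition and does not touch the silyl ether or the olefins.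

Step 8
Reactants: 11 (2E,4E)-5-[(1R,4S)-4-(tert-butyldimethylsilyloxy)-2,6,6-trimethylcyclohex-2-en-1-yl]-3-methylpenta-2,4-dien-1-ol
Product: 13 [(2E,4E)-5-[(1R,4S)-4-(tert-butyldimethylsilyloxy)-2,6,6-trimethylcyclohex-2-en-1-yl]-3-methylpenta-2,4-dien-1-yl]triphenylphosphonium bromide, via allylic bromide 12 (not isolated)
Conditions: CBr4, PPh3, CH2Cl2, 0 °C; then further PPh3, rt
Reagents that add atoms: tetrabromomethane, BrC(Br)(Br)Br; triphenylphosphine, c1ccc(cc1)P(c1ccccc1)c1ccccc1
Why: Appel bromination of the primary dienylic alcohol followed by SN2 quaternisation of the labile bromide with triphenylphosphine in the same flask gives the phosphonium salt under neutral conditions, avoiding the strong acid that would ionise the allylic C3 silyl ether.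

Step 9
Reactants: 14 chloroacetaldehyde (50% aqueous solution), 15 ethyl 2-(triphenylphosphoranylidene)propanoate
Product: 16 ethyl (E)-4-chloro-2-methylbut-2-enoate
Conditions: CH2Cl2/H2O, rt
Reagents that add atoms: none
Why: Wittig olefination of an aldehyde with a stabilised ylide is E-selective and tolerates water, so the trisubstituted (E)-enoate with the allylic chloride should form directly.

Step 10
Reactants: 16 ethyl (E)-4-chloro-2-methylbut-2-enoate
Product: 17 ethyl (E)-4-(diethoxyphosphoryl)-2-methylbut-2-enoate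
Conditions: P(OEt)3, NaI (cat.), neat, 140 °C
Reagents that add atoms: triethyl phosphite, CCOP(OCC)OCC
Why: Michaelis–Arbuzov reaction of a primary allylic halide with triethyl phosphite (iodide-assisted) gives the phosphonate with loss of chloroethane and retention of the olefin geometry.

Step 11
Reactants: 17 ethyl (E)-4-(diethoxyphosphoryl)-2-methylbut-2-enoate, 18 (2E,4E,6E)-2,7-dimethylocta-2,4,6-trienedial
Product: 20 ethyl (2E,4E,6E,8E,10E)-2,6,11-trimethyl-12-oxododeca-2,4,6,8,10-pentaenoate, via sodium phosphonate anion 19 (not isolated)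
Conditions: 17, NaH, THF, 0 °C; then added slowly to 18 (2.5 equiv), THF, 0 °C → rt
Reagents that add atoms: none
Why: Horner–Wadsworth–Emmons mono-olefination of the symmetrical dialdehyde, kept in excess to suppress double reaction, should form the new disubstituted olefin E and leave one formyl group for the coupling.

Step 12
Reactants: 13 [(2E,4E)-5-[(1R,4S)-4-(tert-butyldimethylsilyloxy)-2,6,6-trimethylcyclohex-2-en-1-yl]-3-methylpenta-2,4-dien-1-yl]triphenylphosphonium bromide, 20 ethyl (2E,4E,6E,8E,10E)-2,6,11-trimethyl-12-oxododeca-2,4,6,8,10-pentaenoate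
Product: 22 ethyl (2E,4E,6E,8E,10E,12E,14E,16E)-17-[(1R,4S)-4-(tert-butyldimethylsilyloxy)-2,6,6-trimethylcyclohex-2-en-1-yl]-2,6,11,15-tetramethylheptadeca-2,4,6,8,10,12,14,16-octaenoate, via phosphorus ylide 21 (not isolated)
Conditions: 13, NaN(SiMe3)2, THF, −78 °C; then 20, −78 °C → rt; then heptane, reflux, dim light
Reagents that add atoms: none
Why: Wittig olefination of the polyenal with the semi-stabilised allylic ylide forms C11=C12 (the standard C15 + C15 carotenoid coupling), and any hindered (11Z) isomer should relax thermally to the all-E polyene.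

Step 13
Reactants: 22 ethyl (2E,4E,6E,8E,10E,12E,14E,16E)-17-[(1R,4S)-4-(tert-butyldimethylsilyloxy)-2,6,6-trimethylcyclohex-2-en-1-yl]-2,6,11,15-tetramethylheptadeca-2,4,6,8,10,12,14,16-octaenoate
Product: 23 (2E,4E,6E,8E,10E,12E,14E,16E)-17-[(1R,4S)-4-(tert-butyldimethylsilyloxy)-2,6,6-trimethylcyclohex-2-en-1-yl]-2,6,11,15-tetramethylheptadeca-2,4,6,8,10,12,14,16-octaen-1-ol
Conditions: i-Bu2AlH (2.3 equiv), CH2Cl2, −78 °C; aq. sodium potassium tartrate
Reagents that add atoms: none
Why: 1,2-Reduction of the conjugated polyene ester with i-Bu2AlH gives the primary allylic alcohol at C8' without touching the polyene or the silyl ether.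

Step 14
Reactants: 23 (2E,4E,6E,8E,10E,12E,14E,16E)-17-[(1R,4S)-4-(tert-butyldimethylsilyloxy)-2,6,6-trimethylcyclohex-2-en-1-yl]-2,6,11,15-tetramethylheptadeca-2,4,6,8,10,12,14,16-octaen-1-ol
Product: 24 (1S,4R)-4-[(1E,3E,5E,7E,9E,11E,13E,15E)-17-hydroxy-3,7,12,16-tetramethylheptadeca-1,3,5,7,9,11,13,15-octaen-1-yl]-3,5,5-trimethylcyclohex-2-en-1-ol [(3S,6R)-8'-apo-ε-carotene-3,8'-diol]
Conditions: Bu4NF, THF, 0 °C → rt, dim light
Reagents that add atoms: none
Why: Fluoride-mediated desilylation frees the C3 hydroxyl under non-acidic conditions, so the allylic alcohol cannot ionise or epimerise and the polyene is unaffected.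

Compound list
1 | (E)-pent-3-en-2-one | C/C=C/C(C)=O | starting material
2 | (E)-2-(tert-butyldimethylsilyloxy)penta-1,3-diene | C=C(O[Si](C)(C)C(C)(C)C)/C=C/C | intermediate
3 | 3-methylbut-2-enal | CC(C)=CC=O | starting material
4 | (1S,2S)-4-(tert-butyldimethylsilyloxy)-2,6,6-trimethylcyclohex-3-ene-1-carbaldehyde (cis) | C[C@H]1C=C(O[Si](C)(C)C(C)(C)C)CC(C)(C)[C@H]1C=O | intermediate
5 | triethyl 3-methyl-4-phosphonocrotonate [ethyl (E)-4-(diethoxyphosphoryl)-3-methylbut-2-enoate] | CCOC(=O)/C=C(\C)CP(=O)(OCC)OCC | starting material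
6 | lithium salt of the C4 carbanion of 5 | CCOC(=O)/C=C(\C)[CH-]P(=O)(OCC)OCC.[Li+] | intermediate (not isolated)
7 | ethyl (2E,4E)-5-[(1S,2R)-4-(tert-butyldimethylsilyloxy)-2,6,6-trimethylcyclohex-3-en-1-yl]-3-methylpenta-2,4-dienoate | C[C@H]1C=C(O[Si](C)(C)C(C)(C)C)CC(C)(C)[C@H]1/C=C/C(C)=C/C(=O)OCC | intermediate
8 | ethyl (2E,4E)-3-methyl-5-[(1R)-2,6,6-trimethyl-4-oxocyclohex-2-en-1-yl]penta-2,4-dienoate | CC1=CC(=O)CC(C)(C)[C@H]1/C=C/C(C)=C/C(=O)OCC | intermediate
9 | ethyl (2E,4E)-5-[(1R,4S)-4-hydroxy-2,6,6-trimethylcyclohex-2-en-1-yl]-3-methylpenta-2,4-dienoate | CC1=C[C@@H](O)CC(C)(C)[C@H]1/C=C/C(C)=C/C(=O)OCC | intermediate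
10 | ethyl (2E,4E)-5-[(1R,4S)-4-(tert-butyldimethylsilyloxy)-2,6,6-trimethylcyclohex-2-en-1-yl]-3-methylpenta-2,4-dienoate | CC1=C[C@@H](O[Si](C)(C)C(C)(C)C)CC(C)(C)[C@H]1/C=C/C(C)=C/C(=O)OCC | intermediate
11 | (2E,4E)-5-[(1R,4S)-4-(tert-butyldimethylsilyloxy)-2,6,6-trimethylcyclohex-2-en-1-yl]-3-methylpenta-2,4-dien-1-ol | CC1=C[C@@H](O[Si](C)(C)C(C)(C)C)CC(C)(C)[C@H]1/C=C/C(C)=C/CO | intermediate
12 | (2E,4E)-5-[(1R,4S)-4-(tert-butyldimethylsilyloxy)-2,6,6-trimethylcyclohex-2-en-1-yl]-3-methylpenta-2,4-dienyl bromide | CC1=C[C@@H](O[Si](C)(C)C(C)(C)C)CC(C)(C)[C@H]1/C=C/C(C)=C/CBr | intermediate (not isolated)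
13 | [(2E,4E)-5-[(1R,4S)-4-(tert-butyldimethylsilyloxy)-2,6,6-trimethylcyclohex-2-en-1-yl]-3-methylpenta-2,4-dien-1-yl]triphenylphosphonium bromide | CC1=C[C@@H](O[Si](C)(C)C(C)(C)C)CC(C)(C)[C@H]1/C=C/C(C)=C/C[P+](c2ccccc2)(c2ccccc2)c2ccccc2.[Br-] | intermediate
14 | chloroacetaldehyde | ClCC=O | starting material
15 | ethyl 2-(triphenylphosphoranylidene)propanoate | CCOC(=O)C(C)=P(c1ccccc1)(c1ccccc1)c1ccccc1 | starting material
16 | ethyl (E)-4-chloro-2-methylbut-2-enoate | CCOC(=O)/C(C)=C/CCl | intermediate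
17 | ethyl (E)-4-(diethoxyphosphoryl)-2-methylbut-2-enoate | CCOC(=O)/C(C)=C/CP(=O)(OCC)OCC | intermediate
18 | (2E,4E,6E)-2,7-dimethylocta-2,4,6-trienedial | O=C/C(C)=C/C=C/C=C(C)/C=O | starting material
19 | sodium salt of the C4 carbanion of 17 | CCOC(=O)/C(C)=C/[CH-]P(=O)(OCC)OCC.[Na+] | intermediate (not isolated)
20 | ethyl (2E,4E,6E,8E,10E)-2,6,11-trimethyl-12-oxododeca-2,4,6,8,10-pentaenoate | O=C/C(C)=C/C=C/C=C(C)/C=C/C=C(\C)C(=O)OCC | intermediate
21 | ylide of 13, [(2E,4E)-5-[(1R,4S)-4-(tert-butyldimethylsilyloxy)-2,6,6-trimethylcyclohex-2-en-1-yl]-3-methylpenta-2,4-dienylidene]triphenylphosphorane | CC1=C[C@@H](O[Si](C)(C)C(C)(C)C)CC(C)(C)[C@H]1/C=C/C(C)=C/C=P(c2ccccc2)(c2ccccc2)c2ccccc2 | intermediate (not isolated)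
22 | ethyl (2E,4E,6E,8E,10E,12E,14E,16E)-17-[(1R,4S)-4-(tert-butyldimethylsilyloxy)-2,6,6-trimethylcyclohex-2-en-1-yl]-2,6,11,15-tetramethylheptadeca-2,4,6,8,10,12,14,16-octaenoate | CC1=C[C@@H](O[Si](C)(C)C(C)(C)C)CC(C)(C)[C@H]1/C=C/C(C)=C/C=C/C(C)=C/C=C/C=C(C)/C=C/C=C(\C)C(=O)OCC | intermediate
23 | (2E,4E,6E,8E,10E,12E,14E,16E)-17-[(1R,4S)-4-(tert-butyldimethylsilyloxy)-2,6,6-trimethylcyclohex-2-en-1-yl]-2,6,11,15-tetramethylheptadeca-2,4,6,8,10,12,14,16-octaen-1-ol | CC1=C[C@@H](O[Si](C)(C)C(C)(C)C)CC(C)(C)[C@H]1/C=C/C(C)=C/C=C/C(C)=C/C=C/C=C(C)/C=C/C=C(\C)CO | intermediate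
24 | (1S,4R)-4-[(1E,3E,5E,7E,9E,11E,13E,15E)-17-hydroxy-3,7,12,16-tetramethylheptadeca-1,3,5,7,9,11,13,15-octaen-1-yl]-3,5,5-trimethylcyclohex-2-en-1-ol | CC1=C[C@@H](O)CC(C)(C)[C@H]1/C=C/C(C)=C/C=C/C(C)=C/C=C/C=C(C)/C=C/C=C(\C)CO | target

Total step count: 14. Longest linear sequence: 11 (steps 1–8 and 12–14); steps 9–11 form the side branch.

Steps most likely to fail

Step 2 (Proposed new method). The β,β-dimethyl enal may be activated too weakly, silyl transfer may release an achiral silyl triflimide that catalyses a racemic background reaction or Mukaiyama addition, and facial selectivity may be low or reversed. Fallback with known chemistry: 2 and 3 are combined under the achiral mixed Lewis acid AlBr3/AlMe3 (toluene/CH2Cl2, −5 °C), conditions of the kind used for hindered silyloxydienes with β,β-disubstituted carbonyl dienophiles, to give the racemic cis aldehyde F1. Steps 3, 4 and 5 are then run unchanged on racemic material and should give the racemic dienoate F2, the racemic enone F3 and the racemic cis alcohol F4. F4 is acylated with (1S)-camphanoyl chloride (pyridine, DMAP, CH2Cl2), the two diastereomeric esters are separated by chromatography or crystallisation, and the (1R,4S)-configured camphanate F5 is ethanolysed (K2CO3, EtOH) to rejoin the route at 9.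

Step 3. Addition of the phosphonate carbanion to the hindered formyl group may be slower than enolisation at C6, which would erode enantiopurity once C5 is flattened. Fallback: 4 is heated in toluene with the neutral stabilised ylide 1-(triphenylphosphoranylidene)propan-2-one, which is too weakly basic to enolise the aldehyde, to give the (E)-methyl ketone F6. A Horner–Wadsworth–Emmons reaction of this ketone with triethyl phosphonoacetate (NaH, THF), carried out when C6 is no longer α to a formyl group, then gives 7 after removal of the (2Z) isomer.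

Step 5. Hydride delivery may show poor facial selectivity, the axial C1 methyl group diverting attack to the other face and giving the trans epimer. Fallback: 8 is reduced with LiBH(s-Bu)3 (THF, −78 °C), which should attack equatorially, away from the axial C1 methyl, and give mainly the trans alcohol F7 (the same compound as the minor product of step 5). Mitsunobu reaction of F7 with 4-nitrobenzoic acid (PPh3, diisopropyl azodicarboxylate, THF) inverts C3 to the cis 4-nitrobenzoate F8, and ethanolysis (K2CO3, EtOH) returns to the route at 9.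

Further compounds
F1 | step 2 | racemic cis-4-(tert-butyldimethylsilyloxy)-2,6,6-trimethylcyclohex-3-ene-1-carbaldehyde (racemate of 4) | CC1C=C(O[Si](C)(C)C(C)(C)C)CC(C)(C)C1C=O
F2 | step 2 | racemic ethyl (2E,4E)-5-[cis-4-(tert-butyldimethylsilyloxy)-2,6,6-trimethylcyclohex-3-en-1-yl]-3-methylpenta-2,4-dienoate (racemate of 7) | CC1C=C(O[Si](C)(C)C(C)(C)C)CC(C)(C)C1/C=C/C(C)=C/C(=O)OCC
F3 | step 2 | racemic ethyl (2E,4E)-3-methyl-5-(2,6,6-trimethyl-4-oxocyclohex-2-en-1-yl)penta-2,4-dienoate (racemate of 8) | CC1=CC(=O)CC(C)(C)C1/C=C/C(C)=C/C(=O)OCC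
F4 | step 2 | racemic ethyl (2E,4E)-5-(cis-4-hydroxy-2,6,6-trimethylcyclohex-2-en-1-yl)-3-methylpenta-2,4-dienoate (racemate of 9) | CC1=CC(O)CC(C)(C)C1/C=C/C(C)=C/C(=O)OCC
F5 | step 2 | (1S,4R)-4-[(1E,3E)-5-ethoxy-3-methyl-5-oxopenta-1,3-dien-1-yl]-3,5,5-trimethylcyclohex-2-en-1-yl (1S,4R)-4,7,7-trimethyl-3-oxo-2-oxabicyclo[2.2.1]heptane-1-carboxylate [(1S)-camphanate of 9] | CC1=C[C@@H](OC(=O)[C@@]23CC[C@@](C)(C(=O)O2)C3(C)C)CC(C)(C)[C@H]1/C=C/C(C)=C/C(=O)OCC
F6 | step 3 | (E)-4-[(1S,2R)-4-(tert-butyldimethylsilyloxy)-2,6,6-trimethylcyclohex-3-en-1-yl]but-3-en-2-one | C[C@H]1C=C(O[Si](C)(C)C(C)(C)C)CC(C)(C)[C@H]1/C=C/C(C)=O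
F7 | step 5 | ethyl (2E,4E)-5-[(1R,4R)-4-hydroxy-2,6,6-trimethylcyclohex-2-en-1-yl]-3-methylpenta-2,4-dienoate (trans epimer of 9) | CC1=C[C@H](O)CC(C)(C)[C@H]1/C=C/C(C)=C/C(=O)OCC
F8 | step 5 | (1S,4R)-4-[(1E,3E)-5-ethoxy-3-methyl-5-oxopenta-1,3-dien-1-yl]-3,5,5-trimethylcyclohex-2-en-1-yl 4-nitrobenzoate | CC1=C[C@@H](OC(=O)c2ccc(cc2)[N+](=O)[O-])CC(C)(C)[C@H]1/C=C/C(C)=C/C(=O)OCC
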